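Read the earlier runs for the rate at which target is gained, not for the amounts, and ask how fast that rate dies away.

| flask | starting material | reagent | protic impurity | temperature | remark | time |
|---|---|---|---|---|---|---|
| zeta | 0.70 M | 0.70 equiv | 0.50 M | −12 °C | run made earlier |  |
| eta | 1.1 M | 0.70 equiv | 0.50 M | 15 °C | run made earlier |  |
| gamma | 0.50 M | 0.70 equiv | 0.75 M | −12 °C | run made earlier |  |
| south-east | 0.50 M | 0.700 equiv | 0.500 M |  | at 25 °C until 2.5 min, from then on at −25 °C | 12 min |
| east | 0.50 M | 0.700 equiv | 0.500 M | 25 °C |  | 12 min |
| south-west | 0.50 M | 0.700 equiv | 0.500 M | −25 °C |  | 12 min |
| north-east | 0.50 M | 0.700 equiv | 0.500 M | 0 °C |  | 12 min |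

- zeta (time / min: target / %, isomer of the product A / %): 5.00: 12.1, 0.9; 12.0: 18.3, 0.8; 25.0: 21.1, 2.4; 60.0: 21.0, 2.2
- eta (time / min: target / %, isomer of the product A / %): 1.33: 19.8, 6.1; 3.00: 23.1, 7.6; 6.00: 22.6, 9.3; 15.0: 22.7, 10.3
- gamma (time / min: target / %, isomer of the product A / %): 8.00: 9.2, 0.3; 20.0: 10.7, 1.0; 40.0: 8.9, 0.2; 60.0: 8.9, 0.3

(standard deviation of a reading: 0.5 percentage points)

- the best flask by share of target in all that became target or isomer of the product A or isomer of the product B or over-reaction product; "all alike" if 1.5 percentage points covers them all (south-east / east / south-west / north-east / all alike)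
- share of target in all that became target or isomer of the product A or isomer of the product B or over-reaction product, south-east
- share of target in all that became target or isomer of the product A or isomer of the product B or over-reaction product, east
- share of target in all that became target or isomer of the product A or isomer of the product B or over-reaction product, south-west
- share of target in all that became target or isomer of the product A or isomer of the product B or over-reaction product, north-east



In the zeta run target climbs to a plateau near 21.0 %. Suppose the target still to come shrinks by a constant fraction each minute. The first reading then gives: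

clock, zeta = ln(plateau / (plateau − first reading)) / time = 0.172 /min

This clock, the fractional fall per minute in the target still to come, is an empirical number read from the curve of target, and the reading at 12.0 min gives 0.171 /min. The gain therefore starts at 0.0361 /min of the charge, and its rate has fallen by a factor 2.36 at 5.00 min.

The eta run has the same protic impurity and is warmer. Its first reading gives 1.55 /min, a factor 9.01 between −12 °C and 15 °C, though its starting material differs. Our flasks hold 0.500 M of protic impurity too, so we take the logarithm of the clock as linear in temperature and count lives, clock times time:

south-west: 0.0596 /min, lives 0.715, gain still to come 48.9 %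

north-east: 0.456 /min, lives 5.47

east: 3.49 /min, lives 41.9; south-east, 8.73 lives before the change

South-west has the fewest lives. In the eta run isomer of the product A rose from 7.6 % to 10.3 % while target stayed flat, so we commit to south-west as best. Our reckoning gives no percentages, and there it differs from the forecast.

The forecast named south-west and gave 79 % for south-east, 74 % for east, 91 % for south-west and 85 % for north-east: “Cold looks best, though the concentration and impurity dependences are confounded.”

The flasks give south-west as best, with 46.5 % for south-east, 29.0 % for east, 96.1 % for south-west and 69.0 % for north-east.

    starting material + reagent ⇌ target (K = 6.00 /M, k = 0.0170 /M/s, Ea = 43.0 kJ/mol, ΔH = −80.0 kJ/mol)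
    target ⇌ isomer of the product B (K = 0.460, k = 0.0100 /s, Ea = 77.0 kJ/mol, ΔH = −6.00 kJ/mol)
    starting material + protic impurity → quenched substrate (k = 0.0870 /M/s, Ea = 45.0 kJ/mol)
    reagent + target → over-reaction product (k = 0.00140 /M/s, Ea = 52.0 kJ/mol)
    starting material + reagent ⇌ isomer of the product A (K = 17.0 /M, k = 0.00630 /M/s, Ea = 74.0 kJ/mol, ΔH = −66.0 kJ/mol)
    (constants at 25 °C)

In south-west, where the clock left 48.9 % of the gain to come, starting material stood at 48.5 % beside 8.33 % of target at 12 min, still being quenched by protic impurity with a half-life of 18 min, while target and isomer of the product B relaxed with a half-life of 4.31 h, far longer than the time. In east, starting material was down to 1.15 % at 12 min, with 4.06 % of target beside 6.24 % of isomer of the product A. For the same flask as south-west at −10 °C, the clock is 0.202 /min, which leaves 8.86 % to come; that flask holds 16.4 % of starting material and 13.8 % of target, a share of 86.0 %.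

All runs come from a simulation for an exercise; the scatter is artificial.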